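**Retrosynthetic overview**

1. The target 16 is an acylated 2H-chromene (ring A) joined through one CH2 to an enantiopure dearomatised acylphloroglucinol (ring B). The bridge is cut at ring B C6–CH2 (reductive Knoevenagel), giving chromene aldehyde 10 and (R)-dienone 14.
2. The route rests on one feature of ring A (O1, gem-dimethyl C2, C3=C4, C4a, C5–OH, C6–CH2, C7–OH, C8–hexanoyl, C8a): O1 lies para to C6. In 2,4,6-trihydroxybenzaldehyde the 4-oxygen is para to the formyl carbon (the future bridge CH2), and its two ortho carbons C3 and C5 are mirror-equivalent.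
3. The pyran ring is therefore closed from the para O-(1,1-dimethylpropargyl) ether 4 by a Claisen/oxa-6π cascade (bonds C4a–C4 and O1–C2). C8, then the only free arene carbon, is hexanoylated afterwards.
4. Ring B comes from 2,4,6-trihydroxy-3-methylacetophenone by a palladium-catalysed asymmetric dearomative geranylation, which sets the only stereocentre.
5. Ring order: arene of ring A (bought), pyran ring (step 3), ring B carbocycle (bought as arene, dearomatised in step 6), fragment union last (step 7).

Key step: step 3

Assumption: the descriptor R at the quaternary carbon of 14 and 16 refers to the tautomers drawn in their SMILES strings. The hand of the ligand is chosen to give this enantiomer in step 6.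

**Route**

Step 1
Reactants: 1 2-methylbut-3-yn-2-ol
Product: 2 methyl 2-methylbut-3-yn-2-yl carbonate
Conditions: ClCO2Me, pyridine, DMAP (cat.), CH2Cl2, 0 °C to rt
Reagents that add atoms: methyl chloroformate, COC(=O)Cl
Why: DMAP-catalysed O-acylation of the tertiary propargylic alcohol with a chloroformate (carbonate formation) is routine and installs the leaving group needed for the copper step.

Step 2
Reactants: 3 2,4,6-trihydroxybenzaldehyde; 2 methyl 2-methylbut-3-yn-2-yl carbonate
Product: 4 2,6-dihydroxy-4-[(2-methylbut-3-yn-2-yl)oxy]benzaldehyde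
Conditions: CuCl2·2H2O (cat.), DBU (1.1 equiv), 2 (1.05 equiv), MeCN, −5 to 0 °C
Reagents that add atoms: none
Why: Copper-catalysed propargylic etherification (through a copper acetylide/allenylidene) should take place at the phenoxide of the 4-OH, the most acidic hydroxyl and the only one not hydrogen-bonded to the formyl group, so one equivalent of carbonate should give the mono para ether.

Step 3
Reactants: 4 2,6-dihydroxy-4-[(2-methylbut-3-yn-2-yl)oxy]benzaldehyde
Product: 8 5,7-dihydroxy-2,2-dimethyl-2H-chromene-6-carbaldehyde, via allenyl cyclohexadienone 5 (not isolated), via ortho-allenylphenol 6 (not isolated), via ortho-quinone methide 7 (not isolated)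
Conditions: degassed o-xylene, 140 °C, Ar
Reagents that add atoms: none
Why: Heat drives an aryl propargyl ether Claisen rearrangement: the [3,3] shift moves the 1,1-dimethylpropargyl group from O4 to the ortho carbon and forms the C4a–C4 bond in allenyl dienone 5, enolisation gives allenylphenol 6, a 1,5-hydrogen shift from the phenolic OH to the central allene carbon gives ortho-quinone methide 7, and this 1-oxatriene closes to the chromene. The closest known reaction type is the thermal conversion of aryl 1,1-dimethylpropargyl ethers into 2,2-dimethyl-2H-chromenes. The pyran ring, the only ring formed, closes by thermal disrotatory oxa-6π electrocyclisation, which makes the O1–C2 bond on the same oxygen that carried the propargyl group. No stereocentre is created. The step needs only regiocontrol, and the substrate secures it: the ether oxygen is para to the formyl group, its two ortho carbons are related by the mirror plane through C1 and C4, and the two other hydroxyls are meta to the ether and stay chelated to the aldehyde, so only the chromene with O1 para to the formyl carbon can form. The neutral, base-free medium favours electrocyclisation over benzofuran formation, and C8 is left as the only free arene carbon for step 4.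

Step 4
Reactants: 8 5,7-dihydroxy-2,2-dimethyl-2H-chromene-6-carbaldehyde; 9 hexanoyl chloride
Product: 10 8-hexanoyl-5,7-dihydroxy-2,2-dimethyl-2H-chromene-6-carbaldehyde
Conditions: TiCl4 (3 equiv), CH2Cl2, −20 °C to rt; cold dilute HCl work-up
Reagents that add atoms: none
Why: Friedel–Crafts acylation, in which the titanium phenoxide directs the acylium ion to C8, the only unsubstituted ring carbon, which is ortho to O1 and the 7-OH and para to the 5-OH.

Step 5
Reactants: 11 geraniol
Product: 12 geranyl methyl carbonate
Conditions: ClCO2Me, pyridine, CH2Cl2, 0 °C to rt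
Reagents that add atoms: methyl chloroformate, COC(=O)Cl
Why: Standard O-acylation of a primary allylic alcohol with a chloroformate, which leaves the E alkene untouched.

Step 6
Reactants: 13 2,4,6-trihydroxy-3-methylacetophenone; 12 geranyl methyl carbonate
Product: 14 (4R)-2-acetyl-4-[(2E)-3,7-dimethylocta-2,6-dien-1-yl]-3,5-dihydroxy-4-methylcyclohexa-2,5-dien-1-one
Conditions: Pd2(dba)3·CHCl3 (cat.), DACH-phenyl Trost ligand (cat.; the antipode that gives (R)-14), 13 (1.2 equiv), degassed THF, 0 °C to rt
Reagents that add atoms: none
Why: Proposed new method: zerovalent palladium ionises carbonate 12 to a π-geranyl palladium cation and, after loss of CO2, methoxide, which deprotonates 13; the phloroglucinolate attacks the unsubstituted allyl terminus from outside the metal (linear product, E geometry kept) through C3, its most electron-rich carbon and the one that base-mediated alkylations of C-alkyl acylphloroglucinols favour, while any O-geranyl ether can re-ionise and drain to the C-alkylated dienone; the chiral pocket of the diphosphine tells the acetyl-flanked side of the flat nucleophile from the hydrogen-flanked side and so sets the new quaternary stereocentre as R by catalyst-controlled enantiofacial selection. The closest known reaction types are the palladium-catalysed asymmetric allylic dearomatisation of substituted naphthols and phenols with Trost-type ligands, the enantioselective linear geranylation of prochiral carbon nucleophiles with the same ligands, and the racemic base-mediated dearomative alkylation of acylphloroglucinols.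

Step 7
Reactants: 10 8-hexanoyl-5,7-dihydroxy-2,2-dimethyl-2H-chromene-6-carbaldehyde; 14 (4R)-2-acetyl-4-[(2E)-3,7-dimethylocta-2,6-dien-1-yl]-3,5-dihydroxy-4-methylcyclohexa-2,5-dien-1-one
Product: 16 (4R)-2-acetyl-4-[(2E)-3,7-dimethylocta-2,6-dien-1-yl]-6-[(8-hexanoyl-5,7-dihydroxy-2,2-dimethyl-2H-chromen-6-yl)methyl]-3,5-dihydroxy-4-methylcyclohexa-2,5-dien-1-one (CNP0319887.1), via benzylidene triketone 15 (not isolated)
Conditions: L-proline (20 mol %), Hantzsch ester (diethyl 2,6-dimethyl-1,4-dihydropyridine-3,5-dicarboxylate, 1.2 equiv), CH2Cl2, rt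
Reagents that add atoms: none
Why: Organocatalytic three-component reductive alkylation (Knoevenagel condensation, then conjugate transfer hydrogenation): C6 of the vinylogous acid 14 attacks the proline-derived iminium of 10, and the electron-poor alkylidene 15 should be reduced by hydride transfer from the Hantzsch ester before a second molecule of 14 can add; the quaternary stereocentre is not touched and no new one forms.

**Compound list**

1 | 2-methylbut-3-yn-2-ol | CC(C)(O)C#C | starting material
2 | methyl 2-methylbut-3-yn-2-yl carbonate | COC(=O)OC(C)(C)C#C | intermediate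
3 | 2,4,6-trihydroxybenzaldehyde | O=Cc1c(O)cc(O)cc1O | starting material
4 | 2,6-dihydroxy-4-[(2-methylbut-3-yn-2-yl)oxy]benzaldehyde | O=Cc1c(O)cc(OC(C)(C)C#C)cc1O | intermediate
5 | 2,6-dihydroxy-3-(3-methylbuta-1,2-dien-1-yl)-4-oxocyclohexa-1,5-diene-1-carbaldehyde (allenyl cyclohexadienone, transient, racemic) | O=CC1=C(O)C(C=C=C(C)C)C(=O)C=C1O | intermediate
6 | 2,4,6-trihydroxy-3-(3-methylbuta-1,2-dien-1-yl)benzaldehyde (ortho-allenylphenol) | O=Cc1c(O)c(C=C=C(C)C)c(O)cc1O | intermediate
7 | 2,6-dihydroxy-3-(3-methylbut-2-en-1-ylidene)-4-oxocyclohexa-1,5-diene-1-carbaldehyde (ortho-quinone methide; exocyclic CH cis to the ring carbonyl for closure) | O=CC1=C(O)C(=CC=C(C)C)C(=O)C=C1O | intermediate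
8 | 5,7-dihydroxy-2,2-dimethyl-2H-chromene-6-carbaldehyde | O=Cc1c(O)cc2OC(C)(C)C=Cc2c1O | intermediate
9 | hexanoyl chloride | CCCCCC(=O)Cl | starting material
10 | 8-hexanoyl-5,7-dihydroxy-2,2-dimethyl-2H-chromene-6-carbaldehyde | CCCCCC(=O)c1c(O)c(C=O)c(O)c2c1OC(C)(C)C=C2 | intermediate
11 | geraniol, (2E)-3,7-dimethylocta-2,6-dien-1-ol | OC/C=C(\C)CCC=C(C)C | starting material
12 | geranyl methyl carbonate, (2E)-3,7-dimethylocta-2,6-dien-1-yl methyl carbonate | COC(=O)OC/C=C(\C)CCC=C(C)C | intermediate
13 | 2,4,6-trihydroxy-3-methylacetophenone | CC(=O)c1c(O)cc(O)c(C)c1O | starting material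
14 | (4R)-2-acetyl-4-[(2E)-3,7-dimethylocta-2,6-dien-1-yl]-3,5-dihydroxy-4-methylcyclohexa-2,5-dien-1-one | O=C1C=C(O)[C@@](C)(C/C=C(\C)CCC=C(C)C)C(O)=C1C(C)=O | intermediate
15 | 2-acetyl-4-[(2E)-3,7-dimethylocta-2,6-dien-1-yl]-6-[(8-hexanoyl-5,7-dihydroxy-2,2-dimethyl-2H-chromen-6-yl)methylidene]-3-hydroxy-4-methylcyclohex-2-ene-1,5-dione (benzylidene triketone; quaternary centre arranged as in 14, formally 4S in this tautomer; alkylidene geometry not defined) | CCCCCC(=O)c1c(O)c(C=C2C(=O)[C@@](C)(C/C=C(\C)CCC=C(C)C)C(O)=C(C(C)=O)C2=O)c(O)c2c1OC(C)(C)C=C2 | intermediate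
16 | (4R)-2-acetyl-4-[(2E)-3,7-dimethylocta-2,6-dien-1-yl]-6-[(8-hexanoyl-5,7-dihydroxy-2,2-dimethyl-2H-chromen-6-yl)methyl]-3,5-dihydroxy-4-methylcyclohexa-2,5-dien-1-one (CNP0319887.1) | CCCCCC(=O)c1c(O)c(CC2=C(O)[C@@](C)(C/C=C(\C)CCC=C(C)C)C(O)=C(C(C)=O)C2=O)c(O)c2c1OC(C)(C)C=C2 | target

**Step count**

Total steps: 7. Longest linear sequence: 5 steps (steps 1, 2, 3, 4 and 7). Steps 5 and 6 form the convergent ring B branch.

**Steps most likely to fail**

1. Step 6 (Proposed new method).
 - What may go wrong: poor facial discrimination at the methyl-bearing carbon; competing attack through the unsubstituted C5 or through oxygen; branched attack or E/Z scrambling in the π-allyl complex; a second allylation of the product; erosion of enantiopurity by reversible ionisation of the product by zerovalent palladium.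
 - Fallback (known chemistry, sets out from 13, returns at 14): geranyl bromide and NaOMe in MeOH at 0 °C, the established base-mediated alkylative dearomatisation of acylphloroglucinols, should give racemic 2-acetyl-4-[(2E)-3,7-dimethylocta-2,6-dien-1-yl]-3,5-dihydroxy-4-methylcyclohexa-2,5-dien-1-one F1 after separation from aromatic C5-geranyl and O-geranyl isomers. Preparative supercritical-fluid chromatography on a polysaccharide chiral stationary phase then delivers the R enantiomer 14. Its absolute configuration would be secured by X-ray analysis of a crystalline derivative or by comparing calculated and recorded circular dichroism.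

2. Step 4.
 - What may go wrong: acid-promoted hydrochlorination or oligomerisation at the C3=C4 double bond of the chromene; sluggish substitution because the ring already carries the formyl group; attack of the acyl chloride on the aldehyde.
 - Fallback (anionic instead of electrophilic acylation, sets out from 8, returns at 10): the phenols are capped with MOMCl and NaH in DMF at 0 °C to give 5,7-bis(methoxymethoxy)-2,2-dimethyl-2H-chromene-6-carbaldehyde F2. The aldehyde is masked in the flask with LiN(Me)CH2CH2NMe2 in THF at −78 °C as the lithium α-amino alkoxide F3. n-BuLi then removes the C8 proton, which lies between O1 and the 7-OMOM group, to give the 8-lithio species F4. N-Methoxy-N-methylhexanamide is added to give the tetrahedral amide adduct F5. Aqueous NH4Cl releases 8-hexanoyl-5,7-bis(methoxymethoxy)-2,2-dimethyl-2H-chromene-6-carbaldehyde F6. HCl in MeOH at 40 °C removes both MOM groups and gives 10.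

3. Step 7.
 - What may go wrong: slow iminium and Knoevenagel formation at the doubly chelated, di-ortho-substituted aldehyde; capture of the alkylidene by a second molecule of 14; ring closure of a ring A hydroxyl onto ring B (xanthene formation) before hydride transfer.
 - Fallback (quinone methide route, sets out from 10, returns at 16): reductive amination of 10 with Me2NH and NaBH(OAc)3 in 1,2-dichloroethane at rt should give the Mannich base 1-{6-[(dimethylamino)methyl]-5,7-dihydroxy-2,2-dimethyl-2H-chromen-8-yl}hexan-1-one F7. Heating F7 with 14 in toluene at 90 °C expels dimethylamine to form 8-hexanoyl-7-hydroxy-2,2-dimethyl-6-methylidene-2H-chromen-5(6H)-one F8 (the ortho-quinone methide). C6 of 14 traps F8 by Michael addition to give 16, and the formyl carbon still becomes the bridge.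

**Further compounds**

F1 | step 6 | racemic 2-acetyl-4-[(2E)-3,7-dimethylocta-2,6-dien-1-yl]-3,5-dihydroxy-4-methylcyclohexa-2,5-dien-1-one | O=C1C=C(O)C(C)(C/C=C(\C)CCC=C(C)C)C(O)=C1C(C)=O
F2 | step 4 | 5,7-bis(methoxymethoxy)-2,2-dimethyl-2H-chromene-6-carbaldehyde | O=Cc1c(OCOC)cc2OC(C)(C)C=Cc2c1OCOC
F3 | step 4 | lithium [5,7-bis(methoxymethoxy)-2,2-dimethyl-2H-chromen-6-yl]{[2-(dimethylamino)ethyl](methyl)amino}methanolate | [Li+].[O-]C(N(C)CCN(C)C)c1c(OCOC)cc2OC(C)(C)C=Cc2c1OCOC
F4 | step 4 | 8-lithio derivative of F3 | [Li+].[O-]C(N(C)CCN(C)C)c1c(OCOC)c([Li])c2OC(C)(C)C=Cc2c1OCOC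
F5 | step 4 | dilithium tetrahedral adduct of F4 with N-methoxy-N-methylhexanamide | [Li+].[Li+].[O-]C(N(C)CCN(C)C)c1c(OCOC)c(C([O-])(CCCCC)N(C)OC)c2OC(C)(C)C=Cc2c1OCOC
F6 | step 4 | 8-hexanoyl-5,7-bis(methoxymethoxy)-2,2-dimethyl-2H-chromene-6-carbaldehyde | CCCCCC(=O)c1c(OCOC)c(C=O)c(OCOC)c2c1OC(C)(C)C=C2
F7 | step 7 | 1-{6-[(dimethylamino)methyl]-5,7-dihydroxy-2,2-dimethyl-2H-chromen-8-yl}hexan-1-one | CCCCCC(=O)c1c(O)c(CN(C)C)c(O)c2c1OC(C)(C)C=C2
F8 | step 7 | 8-hexanoyl-7-hydroxy-2,2-dimethyl-6-methylidene-2H-chromen-5(6H)-one | C=C1C(O)=C(C(=O)CCCCC)C2=C(C=CC(C)(C)O2)C1=O
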